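I chose to reckon with what was left and not with what was made: u is the percent of the charged Q not in D, so Q, L and J together.

common to all: X 1.5 mM
- epsilon: Q 1.3 M; run made earlier
- delta: Q 3 M; run made earlier
- flask: Q 2.0 M; time 8.0 d

- epsilon (time / d: L / %, D / %, J / %): 0.625: 16.5, 25.5, 0; 1.67: 18.3, 41.1, 4.2; 3.00: 18.9, 46.8, 7.9; 5.00: 15.1, 55.7, 12.1; 8.00: 9.5, 63.4, 13.6; 10.0: 8.0, 65.3, 14.4
- delta (time / d: L / %, D / %, J / %): 0.625: 14.0, 44.0, 1.5; 1.67: 13.3, 59.8, 2.9; 3.00: 12.0, 66.8, 5.2; 5.00: 8.7, 74.5, 5.5; 8.00: 5.7, 79.1, 8.8; 10.0: 6.3, 78.3, 8.7

(standard deviation of a reading: 1 percentage point)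

1. how much L the flask holds at 8.0 d, in percent of the Q charged
2. how much D the flask holds at 8.0 d, in percent of the Q charged
3. how much J the flask holds at 8.0 d, in percent of the Q charged

- percent here means Q units held: one D counts as two
- a reading or a percentage of L counts all its forms, free or not

My bench rule was second-order: if a pool is lost in pairs, the odds D/u grow in step with charge c times time, so at one time and one amount of X, the odds per molar hold still. At 8.0 d, u was 36.6% in epsilon and 20.9% in delta, which gave 1.33 /M and 1.26 /M. Their mean, 1.30 /M, is my spending number s, the odds D/u per molar of charge at this time and this X. The rule stopped at its border, though: from the first epsilon reading to the 8.00 d one, the odds per day fell by a factor of 2.53, so s was no rate constant and could not be moved in time.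

The flask shared the time and X of both runs, so I used s across charge: u = 27.8% and D = 72.2%. Taking the mean shares of u in the two runs, I put L at 7.41% and J at 11.0%.

The forecast, reasoning that “D is favoured by higher concentration, which suggests a bimolecular route”, gave L 7.7%, D 72% and J 11%.

The flask gave L 7.52%, D 70.6% and J 10.9%.

    L + X ⇌ J + X, rate k1*[X]*[L] forward; the back reaction follows from the equilibrium constant (K = 2.10, k = 0.00150 /M/s)
    Q + X ⇌ L + X, rate k2*[Q]*[X] forward; the back reaction follows from the equilibrium constant (K = 0.640, k = 0.00320 /M/s)
    2 Q → D (k = 3.00 × 10⁻⁶ /M/s)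
    X + L ⇌ G (K = 0.820 /M, k = 1.30 × 10⁻⁵ /M/s)

The flask's s came to 1.20 /M. At 0.688 d in the flask, the pairing of Q to D used Q 1.4 times as fast as the forward step from Q to L, a ratio of forward rates at that moment. A neighbour flask charged with 0.0060 M of X held D at 58.0%, so its s was 0.691 /M.

Readings and results stem from a simulated flask for an exercise; the scatter is artificial.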